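## Retrosynthetic overview
1. The last step removes four aryl silyl groups. The free 4-hydroxy-2-pyrone (ring D) is cut back to a 3-acetyl group plus malonyl dichloride.
2. The trans-2-aryl-3-acyl dihydrofuran (ring C) comes from a stepwise ionic ring expansion of a donor–acceptor spirocyclopropane. In it the pyrone carbon C3 moves from the ArCH carbon to the CHAc carbon, and the pyrone C4 oxygen takes its place.
3. The spirocyclopropane comes from an amine-catalysed asymmetric Michael-initiated ring closure of a 3-chloro-4-hydroxy-6-styryl-2-pyrone onto an aryl enone.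
4. The styrylpyrone (ring B) comes from the same enone plus malonyl dichloride. The enone comes from catechol and methyl vinyl ketone by bromination, silylation and a Heck reaction.
5. Order of ring formation: styrylpyrone ring B, then cyclopropane, then dihydrofuran ring C, then hydroxypyrone ring D. All 26 carbons come from 2 catechol + 2 methyl vinyl ketone + 2 malonyl dichloride.

Abbreviations: Ar = 3,4-bis(tert-butyldimethylsilyloxy)phenyl; TBS = tert-butyldimethylsilyl; DPEN = 1,2-diphenylethane-1,2-diamine; CSA = camphor-10-sulfonic acid.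

Assumption: (1S,2S)-DPEN shields the enone iminium ion in the same sense as in its (S)-warfarin-type additions; if analysis shows the opposite sense, the (1R,2R)-diamine is used.

## Route

Step 1
Reactants: 1 catechol (benzene-1,2-diol)
Product: 2 4-bromocatechol (4-bromobenzene-1,2-diol)
Conditions: NBS (1.0 equiv), HBF4·OEt2 (1.0 equiv), MeCN, −30 °C → rt
Reagents that add atoms: N-bromosuccinimide, O=C1CCC(=O)N1Br
Why: Electrophilic aromatic bromination goes to the position para to one hydroxyl group, which is the most activated and least hindered site, and one equivalent at low temperature stops at the monobromide.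

Step 2
Reactants: 2 4-bromocatechol
Product: 3 4-bromo-1,2-bis(tert-butyldimethylsilyloxy)benzene (ArBr)
Conditions: TBSCl (2.4 equiv), imidazole (5 equiv), DMF, rt
Reagents that add atoms: tert-butyldimethylsilyl chloride, CC(C)(C)[Si](C)(C)Cl
Why: Imidazole-promoted silylation of phenols masks the oxidation-prone catechol with groups that survive amide bases, HCl in ether and mild acid and leave with fluoride at the end.

Step 3
Reactants: 3 ArBr; 4 methyl vinyl ketone (but-3-en-2-one)
Product: 5 (E)-4-Ar-but-3-en-2-one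
Conditions: Pd(OAc)2 (5 mol%), P(o-tol)3 (12 mol%), Et3N (2 equiv), MeCN, 85 °C, sealed tube, 16 h
Reagents that add atoms: none
Why: In this Mizoroki–Heck reaction zerovalent palladium inserts into the C–Br bond, and syn insertion at the terminal carbon followed by syn β-hydride elimination gives only the E-enone.

Step 4
Reactants: 5 (E)-4-Ar-but-3-en-2-one; 6 malonyl dichloride
Product: 8 6-[(E)-2-Ar-ethenyl]-4-hydroxy-2H-pyran-2-one (di-TBS-hispidin), via silyloxydiene 7 (not isolated)
Conditions: LiN(iPr)2 (1.05 equiv), THF, −78 °C; TMSCl (1.3 equiv), → 0 °C; evaporate, pentane, filter; then 6 (1.0 equiv), Et2O, −78 °C → rt, 12 h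
Reagents that add atoms: chlorotrimethylsilane, C[Si](C)(C)Cl (its Me3Si group is carried by 7 only and leaves again)
Why: The methyl group is the only enolisable site of 5, so a single 2-silyloxydiene forms; its CH2 terminus is C-acylated by malonyl dichloride and the enol oxygen closes onto the second acid chloride (silyl enol ether/malonyl dichloride pyrone annulation, Effenberger type).

Step 5
Reactants: 8 di-TBS-hispidin
Product: 9 3-chloro-6-[(E)-2-Ar-ethenyl]-4-hydroxy-2H-pyran-2-one
Conditions: NCS (1.0 equiv), CH2Cl2, 0 °C → rt, 1 h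
Reagents that add atoms: N-chlorosuccinimide, O=C1CCC(=O)N1Cl
Why: This is an electrophilic α-chlorination of a cyclic β-dicarbonyl enol, and because C3 of the 4-hydroxy-2-pyrone is by far the most nucleophilic carbon, one equivalent leaves the styrene and the arenes untouched.

Step 6 (key step)
Reactants: 9 3-chloropyrone; 5 (E)-4-Ar-but-3-en-2-one (1.3 equiv)
Product: 11 (2S,3S)-3-acetyl-2-Ar-6-[(E)-2-Ar-ethenyl]-2,3-dihydro-4H-furo[3,2-c]pyran-4-one, via spirocyclopropane 10 (not isolated)
Conditions: (1S,2S)-DPEN (20 mol%), AcOH (40 mol%), NaOAc (1.0 equiv), THF, rt, 72 h; then CSA (50 mol%), rt, 2 h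
Reagents that add atoms: none
Why: Proposed new method: an iminium–enamine Michael-initiated ring closure coupled in one flask to an ionic cyclopropane-to-dihydrofuran ring expansion, in which the diamine turns 5 into an iminium ion that is attacked on one face by C3 of the pyronolate of 9 (as in the diamine-catalysed warfarin-type Michael addition, setting the ArCH centre), the enamine so formed is necessarily the internal one and displaces chloride from the now quaternary C3 in a 3-exo-tet closure that places acetyl trans to Ar (as in organocatalytic cyclopropanations with bromomalonates or 3-chlorooxindoles), and the donor–acceptor spirocyclopropane 10 then breaks heterolytically at the bond between the spiro carbon and ArCH to give a p-silyloxybenzyl cation paired with an aromatic pyronolate, which recloses through the C4 oxygen anti to the acetyl group (acid-catalysed Cloke–Wilson-type expansion, known for 2-aryl spirocyclopropane-1,3-diones), so the pyrone carbon ends up on CHAc, the untouched CHAc centre becomes C3 (S) and relays its configuration to C2 (S, trans), and reversible C2–O ionisation under CSA funnels any cis or linear furo[2,3-b]pyran-4-one isomer to trans-11; the new elements are a 3-halo-4-hydroxy-2-pyrone as the one-carbon donor/acceptor, the enone/primary-amine version of this closure, and the in-situ expansion with chirality relay.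

Step 7
Reactants: 11 methyl ketone; 6 malonyl dichloride
Product: 13 (2S,3S)-2-Ar-6-[(E)-2-Ar-ethenyl]-3-(4-hydroxy-2-oxo-2H-pyran-6-yl)-2,3-dihydro-4H-furo[3,2-c]pyran-4-one (tetra-TBS-hypholomine B), via silyl enol ether 12 (not isolated)
Conditions: TMSCl (4 equiv), then LiN(iPr)2 (1.15 equiv), THF, −78 °C, 30 min; evaporate, pentane, filter; then 6 (1.05 equiv), Et2O–CH2Cl2, −78 → 0 °C
Reagents that add atoms: chlorotrimethylsilane, C[Si](C)(C)Cl (its Me3Si group is carried by 12 only and leaves again)
Why: Kinetic deprotonation with in-situ silyl trapping takes the open CH3 proton (the C3–H is tertiary and lies on the face covered by the C2 aryl group), and the terminal silyl enol ether then undergoes the same base-free malonyl dichloride pyrone annulation, so C2 and C3 are not touched and no β-elimination of the pyronolate can start.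

Step 8
Reactants: 13 tetra-TBS-hypholomine B
Product: 14 hypholomine B
Conditions: Et3N·3HF (12 equiv), THF, 0 °C → rt, argon; size-exclusion gel, MeOH
Reagents that add atoms: none
Why: Fluoride-driven cleavage of the four aryl silyl ethers runs under slightly acidic, non-oxidising conditions that spare both pyrones, the styrene, the benzylic C2–O bond and both stereocentres.

## Compound list
1 | catechol | Oc1ccccc1O | starting material
2 | 4-bromocatechol | Oc1ccc(Br)cc1O | intermediate
3 | 4-bromo-1,2-bis(tert-butyldimethylsilyloxy)benzene | CC(C)(C)[Si](C)(C)Oc1ccc(Br)cc1O[Si](C)(C)C(C)(C)C | intermediate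
4 | methyl vinyl ketone | C=CC(C)=O | starting material
5 | (E)-4-[3,4-bis(TBSO)phenyl]but-3-en-2-one | CC(=O)/C=C/c1ccc(O[Si](C)(C)C(C)(C)C)c(O[Si](C)(C)C(C)(C)C)c1 | intermediate
6 | malonyl dichloride | O=C(Cl)CC(=O)Cl | starting material
7 | (E)-4-[3,4-bis(TBSO)phenyl]-2-(trimethylsilyloxy)buta-1,3-diene | C=C(O[Si](C)(C)C)/C=C/c1ccc(O[Si](C)(C)C(C)(C)C)c(O[Si](C)(C)C(C)(C)C)c1 | intermediate
8 | 6-{(E)-2-[3,4-bis(TBSO)phenyl]ethenyl}-4-hydroxy-2H-pyran-2-one | O=c1cc(O)cc(/C=C/c2ccc(O[Si](C)(C)C(C)(C)C)c(O[Si](C)(C)C(C)(C)C)c2)o1 | intermediate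
9 | 3-chloro-6-{(E)-2-[3,4-bis(TBSO)phenyl]ethenyl}-4-hydroxy-2H-pyran-2-one | O=c1c(Cl)c(O)cc(/C=C/c2ccc(O[Si](C)(C)C(C)(C)C)c(O[Si](C)(C)C(C)(C)C)c2)o1 | intermediate
10 | (1R,2S)-1-acetyl-2-Ar-6-[(E)-2-Ar-ethenyl]-5-oxaspiro[2.5]oct-6-ene-4,8-dione (acetyl trans to Ar; either configuration at the spiro centre, both converge) | CC(=O)[C@@H]1[C@@H](c2ccc(O[Si](C)(C)C(C)(C)C)c(O[Si](C)(C)C(C)(C)C)c2)C13C(=O)C=C(/C=C/c2ccc(O[Si](C)(C)C(C)(C)C)c(O[Si](C)(C)C(C)(C)C)c2)OC3=O | intermediate
11 | (2S,3S)-3-acetyl-2-Ar-6-[(E)-2-Ar-ethenyl]-2,3-dihydro-4H-furo[3,2-c]pyran-4-one (trans) | CC(=O)[C@H]1c2c(cc(/C=C/c3ccc(O[Si](C)(C)C(C)(C)C)c(O[Si](C)(C)C(C)(C)C)c3)oc2=O)O[C@@H]1c1ccc(O[Si](C)(C)C(C)(C)C)c(O[Si](C)(C)C(C)(C)C)c1 | intermediate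
12 | (2S,3S)-2-Ar-6-[(E)-2-Ar-ethenyl]-3-[1-(trimethylsilyloxy)ethenyl]-2,3-dihydro-4H-furo[3,2-c]pyran-4-one | C=C(O[Si](C)(C)C)[C@H]1c2c(cc(/C=C/c3ccc(O[Si](C)(C)C(C)(C)C)c(O[Si](C)(C)C(C)(C)C)c3)oc2=O)O[C@@H]1c1ccc(O[Si](C)(C)C(C)(C)C)c(O[Si](C)(C)C(C)(C)C)c1 | intermediate
13 | tetra-TBS-hypholomine B, (2S,3S) | O=c1cc(O)cc([C@H]2c3c(cc(/C=C/c4ccc(O[Si](C)(C)C(C)(C)C)c(O[Si](C)(C)C(C)(C)C)c4)oc3=O)O[C@@H]2c2ccc(O[Si](C)(C)C(C)(C)C)c(O[Si](C)(C)C(C)(C)C)c2)o1 | intermediate
14 | hypholomine B, (2S,3S)-2-(3,4-dihydroxyphenyl)-6-[(E)-2-(3,4-dihydroxyphenyl)ethenyl]-3-(4-hydroxy-2-oxo-2H-pyran-6-yl)-2,3-dihydro-4H-furo[3,2-c]pyran-4-one | O=c1cc(O)cc([C@H]2c3c(cc(/C=C/c4ccc(O)c(O)c4)oc3=O)O[C@@H]2c2ccc(O)c(O)c2)o1 | target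

## Summary
Total step count: 8. Longest linear sequence: 8 (1 → 2 → 3 → 5 → 8 → 9 → 11 → 13 → 14). Enone 5 and malonyl dichloride 6 are each used twice.

## Three steps most likely to fail

**Step 6 (the new cascade).**
- Addition of the hindered chloropyronolate may be slow and reversible.
- Chlorine may transfer to the enamine, and O-alkylation would then give the 2-acetyl-3-aryl regioisomer.
- The ring-opened cation may lose a proton.
- The enantiomeric excess may be modest. It is checked on 11 by chiral HPLC.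

The fallback uses known chemistry, sets out from 8 (together with 5), bypasses 9 and 10, and comes back at 11. Compound 8 and a threefold excess of 5 are heated with Mn(OAc)3·2H2O (2.2 equiv) in AcOH at 70 °C in an oxidative radical annulation. The pyronyl radical adds to the enone α-carbon, the p-silyloxybenzyl radical is oxidised to the cation, and the pyrone oxygen closes trans. This gives 11 as a racemate with the (2R,3R)-enantiomer of 11 F1. The two are separated by preparative HPLC on an amylose tris(3,5-dimethylphenylcarbamate) phase.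

**Step 7.**
- Some enolisation may occur at C3.
- The HCl set free may protodesilylate 12.
- The new pyrone may be O-acylated.

The fallback sets out from 11 and comes back at 13. Commercial mono-tert-butyl malonate is coupled with 1H-benzotriazole (DCC, CH2Cl2) to give tert-butyl 3-(benzotriazol-1-yl)-3-oxopropanoate F2. Soft enolisation of 11 (MgBr2·OEt2, iPr2NEt, CH2Cl2, 0 °C) and C-acylation with F2 follow, with the magnesium chelate of the methyl-side product as the thermodynamic sink. This gives tert-butyl 5-{(2S,3S)-2-Ar-6-[(E)-2-Ar-ethenyl]-4-oxo-2,3-dihydro-4H-furo[3,2-c]pyran-3-yl}-3,5-dioxopentanoate F3. TFA/TFAA in CH2Cl2 at 0 °C removes the tert-butyl group and closes the lactone to 13.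

**Step 4.**
- The silyloxydiene may react as a diene with chlorocarbonylketene formed from 6.
- It may also polymerise under HCl, which would lower the yield of 8.

The fallback sets out from 3 and comes back at 8, and it cuts the pyrone at C5–C6 instead. A Heck reaction of 3 with N-methoxy-N-methylacrylamide (Pd(OAc)2, P(o-tol)3, Et3N) gives (E)-3-Ar-N-methoxy-N-methylacrylamide F4. This acylates the dianion of methyl acetoacetate (NaH, then n-BuLi, THF, −78 → 0 °C) to give methyl (E)-7-Ar-3,5-dioxohept-6-enoate F5. F5 lactonises to 8 with catalytic DBU in dry toluene at reflux.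

## Further compounds
F1 | step 6 | (2R,3R)-enantiomer of 11 | CC(=O)[C@@H]1c2c(cc(/C=C/c3ccc(O[Si](C)(C)C(C)(C)C)c(O[Si](C)(C)C(C)(C)C)c3)oc2=O)O[C@H]1c1ccc(O[Si](C)(C)C(C)(C)C)c(O[Si](C)(C)C(C)(C)C)c1
F2 | step 7 | tert-butyl 3-(benzotriazol-1-yl)-3-oxopropanoate | CC(C)(C)OC(=O)CC(=O)n1nnc2ccccc12
F3 | step 7 | tert-butyl 5-{(2S,3S)-2-Ar-6-[(E)-2-Ar-ethenyl]-4-oxo-2,3-dihydro-4H-furo[3,2-c]pyran-3-yl}-3,5-dioxopentanoate | CC(C)(C)OC(=O)CC(=O)CC(=O)[C@H]1c2c(cc(/C=C/c3ccc(O[Si](C)(C)C(C)(C)C)c(O[Si](C)(C)C(C)(C)C)c3)oc2=O)O[C@@H]1c1ccc(O[Si](C)(C)C(C)(C)C)c(O[Si](C)(C)C(C)(C)C)c1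
F4 | step 4 | (E)-3-[3,4-bis(TBSO)phenyl]-N-methoxy-N-methylacrylamide | CON(C)C(=O)/C=C/c1ccc(O[Si](C)(C)C(C)(C)C)c(O[Si](C)(C)C(C)(C)C)c1
F5 | step 4 | methyl (E)-7-[3,4-bis(TBSO)phenyl]-3,5-dioxohept-6-enoate | COC(=O)CC(=O)CC(=O)/C=C/c1ccc(O[Si](C)(C)C(C)(C)C)c(O[Si](C)(C)C(C)(C)C)c1
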